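## Retrosynthetic overview

1. The target is robinetinidol-(4α→8)-(−)-epigallocatechin 3-O-gallate. The twelve phenols are carried as benzyl ethers, the gallate ester is attached late, and the upper 3-OH is carried as a C3–B(pinacolato) bond that is oxidised with retention.
2. Key disconnection: ring C of the upper unit is opened at C4–C3 (and O1–C2) by a retro-oxa-[4+2] into ortho-quinone methide 16 and (E)-β-borylstyrene 15.
3. Enabling feature: upper C4 is a benzhydrylic carbon on ring A, ortho to the ring-A oxygen O1 (atoms O1–C8a–C4a–C4). Ring A plus C4 is therefore a latent ortho-quinone methide, and the trans C2-aryl/C3-oxygen pair maps onto an E alkene.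
4. The quinone methide precursor, benzhydrol 11, comes from C4–C8 bond formation between the 8-lithio derivative of protected (−)-epigallocatechin and 4-(benzyloxy)-2-hydroxybenzaldehyde. Boronate 15 comes from a boron–Wittig olefination.
5. Ring order: rings D, F and E (lower flavan) arrive intact in (−)-epigallocatechin, which supplies both lower stereocentres. Rings A, B and the galloyl ring G are bought as arenes. Ring C is the only ring built (step 6).

Key step: step 6

Assumption: one enantiomer of the phosphoric acid is matched to the 4S-forming face of quinone methide 16, and it is the one used.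

## Route

Step 1
Reactants: 1 (−)-epigallocatechin; 2 benzyl bromide
Product: 3 (2R,3R)-5,7-bis(benzyloxy)-2-[3,4,5-tris(benzyloxy)phenyl]chroman-3-ol (penta-O-benzyl-(−)-epigallocatechin)
Conditions: BnBr (5.5 equiv), K2CO3, DMF, 0 °C → rt, argon
Reagents that add atoms: benzyl bromide 2, BrCc1ccccc1
Why: Williamson etherification under carbonate base alkylates the five phenols, which are far more acidic than the 3-OH, and leaves the secondary alcohol free; C2 and C3 are untouched provided air is excluded and the temperature is kept low so that base-induced C2 epimerisation stays slow.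

Step 2
Reactants: 3 penta-O-benzyl-(−)-epigallocatechin; 4 chlorotriethylsilane
Product: 5 3-O-triethylsilyl ether of 3
Conditions: Et3SiCl, imidazole, DMF, rt
Reagents that add atoms: chlorotriethylsilane 4, CC[Si](CC)(CC)Cl
Why: Imidazole-promoted silylation of the single remaining hydroxyl gives a silyl ether that should tolerate the organolithium of step 4 and the weak acid of step 6, yet is removable by acid-catalysed methanolysis without fluoride; no stereocentre is formed.

Step 3
Reactants: 5 silyl ether; 6 N-bromosuccinimide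
Product: 7 8-bromo derivative of 5
Conditions: NBS (1.0 equiv), CH2Cl2, −40 → 0 °C
Reagents that add atoms: N-bromosuccinimide 6, O=C1CCC(=O)N1Br
Why: Electrophilic aromatic bromination should occur on the phloroglucinol-type ring D, the most electron-rich ring, and at C8 rather than C6, the regiochemistry established for benzylated flavan-3-ols; no stereocentre is formed.

Step 4
Reactants: 7 8-bromo flavan; 8 4-(benzyloxy)-2-hydroxybenzaldehyde
Product: 11 [4-(benzyloxy)-2-hydroxyphenyl]{(2R,3R)-5,7-bis(benzyloxy)-3-(triethylsilyloxy)-2-[3,4,5-tris(benzyloxy)phenyl]chroman-8-yl}methanol (both carbinol epimers), via aryllithium 9 (not isolated), via sodium phenolate 10 (not isolated)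
Conditions: 7, t-BuLi (2.0 equiv), THF, −78 °C; separately 8, NaH (1.0 equiv), THF, 0 °C; phenolate solution added at −78 °C, then → 0 °C; sat. aq. NH4Cl; chromatography on Et3N-deactivated silica
Reagents that add atoms: 4-(benzyloxy)-2-hydroxybenzaldehyde 8, O=Cc1ccc(OCc2ccccc2)cc1O
Why: Bromine–lithium exchange followed by 1,2-addition of the aryllithium to the aldehyde, whose phenol is masked as its own sodium salt, forms the C4–C8 bond; the new carbinol centre is formed unselectively, which is harmless because it becomes trigonal in step 6.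

Step 5
Reactants: 12 3,4,5-tris(benzyloxy)benzaldehyde; 13 bis[(pinacolato)boryl]methane
Product: 15 (E)-2-{2-[3,4,5-tris(benzyloxy)phenyl]ethenyl}-4,4,5,5-tetramethyl-1,3,2-dioxaborolane, via lithiated diborylmethane 14 (not isolated)
Conditions: lithium 2,2,6,6-tetramethylpiperidide (from n-BuLi and 2,2,6,6-tetramethylpiperidine), THF, 0 °C; then 12, −78 °C → rt; sat. aq. NH4Cl
Reagents that add atoms: bis[(pinacolato)boryl]methane 13, CC1(C)OB(CB2OC(C)(C)C(C)(C)O2)OC1(C)C
Why: Boron–Wittig olefination: the α-boryl carbanion adds to the aldehyde and the β-alkoxide eliminates a boron–oxygen fragment in a syn manner, which for aryl aldehydes should give the E alkenylboronate; no stereocentre is formed.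

Step 6
Reactants: 11 benzhydrol; 15 (E)-styrylboronate
Product: 17 (2R,3R)-5,7-bis(benzyloxy)-8-{(2S,3S,4S)-7-(benzyloxy)-3-(4,4,5,5-tetramethyl-1,3,2-dioxaborolan-2-yl)-2-[3,4,5-tris(benzyloxy)phenyl]chroman-4-yl}-3-(triethylsilyloxy)-2-[3,4,5-tris(benzyloxy)phenyl]chromane, via ortho-quinone methide 16 (not isolated)
Conditions: 15 (2.5 equiv), 3,3'-bis(2,4,6-triisopropylphenyl)-1,1'-binaphthyl-2,2'-diyl hydrogen phosphate (C50H57O4P, 10 mol %; whichever enantiomer leads to the 4S adduct), 4 Å molecular sieves, toluene, 25–40 °C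
Reagents that add atoms: boronate 15, CC1(C)OB(/C=C/c2cc(OCc3ccccc3)c(OCc3ccccc3)c(OCc3ccccc3)c2)OC1(C)C
Why: Proposed new method: the phosphoric acid dehydrates benzhydrol 11 to the (E)-ortho-quinone methide 16 (O1=C8a–C4a=C4 of the upper unit) and stays hydrogen-bonded to its carbonyl oxygen while the borylstyrene adds as the 2π partner in an inverse-electron-demand oxa-[4+2] cycloaddition, the boron-bearing carbon C3 bonding to the methide carbon C4 and C2 bonding to O1; the closest known reaction type is the Brønsted acid-catalysed [4+2] cycloaddition of ortho-quinone methides from ortho-hydroxybenzhydrols with styrenes, here extended to a β-borylstyrene whose C–B bond survives as a masked hydroxyl. Ring C is closed in the cycloaddition mode (suprafacial on both components, asynchronous, with the C3–C4 bond leading), and no other ring is formed. C2 and C3 should come out trans because the E geometry of 15 is transferred stereospecifically, and C4 should come out cis to the C2 aryl and trans to boron from the endo orientation of the styrene aryl over the quinone methide, with the boronate exo and away from the ring-D substituent on C4. The absolute sense (attack on the face of C4 that gives 4S) is to be imposed by the chiral phosphate pocket, and because the lower unit is already (2R,3R) any wrong-face adduct is a diastereomer that should be removable by chromatography. The step needs regioselectivity (C3–C4 rather than C2–C4 bonding), which the C2 aryl group secures by stabilising the positive charge developing at C2 whereas bonding through C2 would place that charge next to the electron-poor boron; it also needs cycloaddition to outrun 1,4-transfer of the alkenyl group from boron, which the non-exchanging pinacol ester and the absence of diol or base should secure.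

Step 7
Reactants: 17 cycloadduct
Product: 18 (2R,3R)-5,7-bis(benzyloxy)-8-{(2S,3S,4S)-7-(benzyloxy)-3-(pinacolatoboryl)-2-[3,4,5-tris(benzyloxy)phenyl]chroman-4-yl}-2-[3,4,5-tris(benzyloxy)phenyl]chroman-3-ol
Conditions: pyridinium p-toluenesulfonate (cat.), MeOH/CH2Cl2, rt
Reagents that add atoms: none
Why: Acid-catalysed methanolysis of the triethylsilyl ether frees the lower 3-OH while the pinacol boronate, the benzyl ethers and the C4–C8 bond are inert to this weak acid, and fluoride, which could trigger β-elimination of the β-aryloxy boronate, is avoided; no stereocentre is touched.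

Step 8
Reactants: 18 alcohol; 19 3,4,5-tris(benzyloxy)benzoyl chloride
Product: 20 3,4,5-tris(benzyloxy)benzoate (lower 3-O-gallate) of 18
Conditions: 19 (1.5 equiv), Et3N, 4-(dimethylamino)pyridine (cat.), CH2Cl2, 0 °C → rt
Reagents that add atoms: 3,4,5-tris(benzyloxy)benzoyl chloride 19, O=C(Cl)c1cc(OCc2ccccc2)c(OCc2ccccc2)c(OCc2ccccc2)c1
Why: Nucleophilic acyl substitution on the only free hydroxyl installs the galloyl group regiospecifically because the upper O3 is still masked as the C–B bond; the configuration at lower C3 is retained since its C–O bond is not broken.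

Step 9
Reactants: 20 boronate ester
Product: 21 dodeca-O-benzyl target, upper unit (2R,3S,4S)-3-hydroxy
Conditions: NaBO3·4H2O, THF/H2O (1:1), rt
Reagents that add atoms: sodium perborate tetrahydrate, [Na+].[O-]OB=O.O.O.O.O
Why: Oxidation of the carbon–boron bond through a peroxoborate with 1,2-migration of C3 from boron to oxygen proceeds with retention and so should set the upper 3-hydroxyl trans to both neighbours, with perborate mild enough for the gallate ester.

Step 10
Reactants: 21 dodeca-O-benzyl target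
Product: 22 target, (2R,3R)-8-[(2R,3S,4S)-3,7-dihydroxy-2-(3,4,5-trihydroxyphenyl)chroman-4-yl]-5,7-dihydroxy-2-(3,4,5-trihydroxyphenyl)chroman-3-yl 3,4,5-trihydroxybenzoate
Conditions: H2 (1 atm), Pd(OH)2 on carbon, THF/MeOH/H2O, rt
Reagents that add atoms: none
Why: Heterogeneous catalytic hydrogenolysis cleaves the twelve benzyl aryl ethers while the ester, the ring C–O bonds and the C4–C8 bond should survive these neutral conditions, leaving all five stereocentres unchanged.

## Compound list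

1 | (−)-epigallocatechin, (2R,3R) | O[C@@H]1Cc2c(O)cc(O)cc2O[C@@H]1c1cc(O)c(O)c(O)c1 | starting material
2 | benzyl bromide | BrCc1ccccc1 | starting material
3 | (2R,3R)-5,7-bis(benzyloxy)-2-[3,4,5-tris(benzyloxy)phenyl]chroman-3-ol | O[C@@H]1Cc2c(OCc3ccccc3)cc(OCc3ccccc3)cc2O[C@@H]1c1cc(OCc2ccccc2)c(OCc2ccccc2)c(OCc2ccccc2)c1 | intermediate
4 | chlorotriethylsilane | CC[Si](CC)(CC)Cl | starting material
5 | (2R,3R)-3-O-triethylsilyl ether of 3 | CC[Si](CC)(CC)O[C@@H]1Cc2c(OCc3ccccc3)cc(OCc3ccccc3)cc2O[C@@H]1c1cc(OCc2ccccc2)c(OCc2ccccc2)c(OCc2ccccc2)c1 | intermediate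
6 | N-bromosuccinimide | O=C1CCC(=O)N1Br | starting material
7 | (2R,3R)-8-bromo derivative of 5 | CC[Si](CC)(CC)O[C@@H]1Cc2c(OCc3ccccc3)cc(OCc3ccccc3)c(Br)c2O[C@@H]1c1cc(OCc2ccccc2)c(OCc2ccccc2)c(OCc2ccccc2)c1 | intermediate
8 | 4-(benzyloxy)-2-hydroxybenzaldehyde | O=Cc1ccc(OCc2ccccc2)cc1O | starting material
9 | (2R,3R)-8-lithio derivative of 5 | CC[Si](CC)(CC)O[C@@H]1Cc2c(OCc3ccccc3)cc(OCc3ccccc3)c([Li])c2O[C@@H]1c1cc(OCc2ccccc2)c(OCc2ccccc2)c(OCc2ccccc2)c1 | intermediate (not isolated)
10 | sodium 5-(benzyloxy)-2-formylphenolate | [Na+].[O-]c1cc(OCc2ccccc2)ccc1C=O | intermediate (not isolated)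
11 | [4-(benzyloxy)-2-hydroxyphenyl]{(2R,3R)-5,7-bis(benzyloxy)-3-(triethylsilyloxy)-2-[3,4,5-tris(benzyloxy)phenyl]chroman-8-yl}methanol, both carbinol epimers | CC[Si](CC)(CC)O[C@@H]1Cc2c(OCc3ccccc3)cc(OCc3ccccc3)c(C(O)c3ccc(OCc4ccccc4)cc3O)c2O[C@@H]1c1cc(OCc2ccccc2)c(OCc2ccccc2)c(OCc2ccccc2)c1 | intermediate
12 | 3,4,5-tris(benzyloxy)benzaldehyde | O=Cc1cc(OCc2ccccc2)c(OCc2ccccc2)c(OCc2ccccc2)c1 | starting material
13 | bis[(pinacolato)boryl]methane | CC1(C)OB(CB2OC(C)(C)C(C)(C)O2)OC1(C)C | starting material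
14 | lithio-bis[(pinacolato)boryl]methane | CC1(C)OB(C([Li])B2OC(C)(C)C(C)(C)O2)OC1(C)C | intermediate (not isolated)
15 | (E)-2-{2-[3,4,5-tris(benzyloxy)phenyl]ethenyl}-4,4,5,5-tetramethyl-1,3,2-dioxaborolane | CC1(C)OB(/C=C/c2cc(OCc3ccccc3)c(OCc3ccccc3)c(OCc3ccccc3)c2)OC1(C)C | intermediate
16 | (6E)-3-(benzyloxy)-6-({(2R,3R)-5,7-bis(benzyloxy)-3-(triethylsilyloxy)-2-[3,4,5-tris(benzyloxy)phenyl]chroman-8-yl}methylidene)cyclohexa-2,4-dien-1-one (ortho-quinone methide) | CC[Si](CC)(CC)O[C@@H]1Cc2c(OCc3ccccc3)cc(OCc3ccccc3)c(/C=C3\C=CC(OCc4ccccc4)=CC3=O)c2O[C@@H]1c1cc(OCc2ccccc2)c(OCc2ccccc2)c(OCc2ccccc2)c1 | intermediate (not isolated)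
17 | cycloadduct: lower (2R,3R) unit with 3-OSiEt3, upper (2S,3S,4S)-3-boryl flavan-4-yl at C8 (the C2 descriptor is S only because boron ranks below carbon; the spatial arrangement is that of the target) | CC[Si](CC)(CC)O[C@@H]1Cc2c(OCc3ccccc3)cc(OCc3ccccc3)c([C@@H]3c4ccc(OCc5ccccc5)cc4O[C@H](c4cc(OCc5ccccc5)c(OCc5ccccc5)c(OCc5ccccc5)c4)[C@H]3B6OC(C)(C)C(C)(C)O6)c2O[C@@H]1c1cc(OCc2ccccc2)c(OCc2ccccc2)c(OCc2ccccc2)c1 | intermediate
18 | desilylated cycloadduct: lower (2R,3R)-3-ol, upper (2S,3S,4S)-3-boryl | O[C@@H]1Cc2c(OCc3ccccc3)cc(OCc3ccccc3)c([C@@H]3c4ccc(OCc5ccccc5)cc4O[C@H](c4cc(OCc5ccccc5)c(OCc5ccccc5)c(OCc5ccccc5)c4)[C@H]3B6OC(C)(C)C(C)(C)O6)c2O[C@@H]1c1cc(OCc2ccccc2)c(OCc2ccccc2)c(OCc2ccccc2)c1 | intermediate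
19 | 3,4,5-tris(benzyloxy)benzoyl chloride | O=C(Cl)c1cc(OCc2ccccc2)c(OCc2ccccc2)c(OCc2ccccc2)c1 | starting material
20 | lower 3-O-[3,4,5-tris(benzyloxy)benzoate] of 18, upper (2S,3S,4S)-3-boryl | O=C(O[C@@H]1Cc2c(OCc3ccccc3)cc(OCc3ccccc3)c([C@@H]3c4ccc(OCc5ccccc5)cc4O[C@H](c4cc(OCc5ccccc5)c(OCc5ccccc5)c(OCc5ccccc5)c4)[C@H]3B6OC(C)(C)C(C)(C)O6)c2O[C@@H]1c1cc(OCc2ccccc2)c(OCc2ccccc2)c(OCc2ccccc2)c1)c1cc(OCc2ccccc2)c(OCc2ccccc2)c(OCc2ccccc2)c1 | intermediate
21 | dodeca-O-benzyl target: lower (2R,3R), upper (2R,3S,4S)-3-ol | O=C(O[C@@H]1Cc2c(OCc3ccccc3)cc(OCc3ccccc3)c([C@@H]3c4ccc(OCc5ccccc5)cc4O[C@H](c4cc(OCc5ccccc5)c(OCc5ccccc5)c(OCc5ccccc5)c4)[C@H]3O)c2O[C@@H]1c1cc(OCc2ccccc2)c(OCc2ccccc2)c(OCc2ccccc2)c1)c1cc(OCc2ccccc2)c(OCc2ccccc2)c(OCc2ccccc2)c1 | intermediate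
22 | (2R,3R)-8-[(2R,3S,4S)-3,7-dihydroxy-2-(3,4,5-trihydroxyphenyl)chroman-4-yl]-5,7-dihydroxy-2-(3,4,5-trihydroxyphenyl)chroman-3-yl 3,4,5-trihydroxybenzoate | O=C(O[C@@H]1Cc2c(O)cc(O)c([C@@H]3c4ccc(O)cc4O[C@H](c4cc(O)c(O)c(O)c4)[C@H]3O)c2O[C@@H]1c1cc(O)c(O)c(O)c1)c1cc(O)c(O)c(O)c1 | target

## Step count and risks

Total step count: 10. Longest linear sequence: 9 steps (steps 1–4 and 6–10 from (−)-epigallocatechin); step 5 is a one-step branch.

Steps most likely to fail:

1. Step 6 (proposed new method). What may go wrong: insufficient face discrimination on the planar quinone methide, cycloaddition too slow with the weakly nucleophilic borylstyrene so that the quinone methide oligomerises, or diversion into 1,4-transfer of the alkenyl group from boron. The fallback uses known flavanyl-cation coupling, sets out from 3 and returns at 21. Alcohol 3 is acylated with 19 (Et3N, 4-(dimethylamino)pyridine, CH2Cl2) to octa-O-benzyl-(−)-epigallocatechin gallate F1. Commercial (+)-dihydrorobinetin is benzylated on its four phenols (2, K2CO3, DMF) to the tetra-O-benzyl flavanonol F2 and reduced with NaBH4 (THF/EtOH) to the flavan-3,4-diol F3. F3 is ionised with trimethylsilyl trifluoromethanesulfonate (Me3SiOSO2CF3, CH2Cl2, −78 °C) in the presence of excess F1. The flavan-4-yl cation should be captured by C8 of ring D trans to the 3-OH in a Friedel–Crafts-type coupling, forming the C4–C8 bond with 4S configuration and giving 21 after separation from any C6-linked isomer.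

2. Step 4. What may go wrong: protonation of the doubly ortho-substituted aryllithium, or slow carbonyl addition to an aldehyde deactivated as its phenolate. The fallback reverses the polarity, sets out from 7 and returns at 11. Aryllithium 9 (from 7 and t-BuLi) is formylated with DMF to the 8-carbaldehyde F4. Commercial 5-(benzyloxy)-2-bromophenol is converted with n-BuLi (2 equiv, THF, −78 °C) into lithium 5-(benzyloxy)-2-lithiophenolate F5, which is used in excess and added to F4 to give 11 after aqueous NH4Cl.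

3. Step 9. What may go wrong: slow oxidation at the hindered secondary boronate under the mild conditions the gallate tolerates, so that perhydrolysis of the ester or ring-opening β-elimination of the boron ate complex competes. The fallback moves the oxidation ahead of the ester, sets out from 17 and returns at 22. Cycloadduct 17 is oxidised with H2O2/NaOH (THF/H2O) to the upper flavan-3-ol F6. Its hydroxyl is benzylated (NaH, 2, DMF) to the benzyl ether F7. The silyl ether is cleaved (pyridinium p-toluenesulfonate, MeOH) to the lower alcohol F8. Acylation with 19 gives the trideca-O-benzyl gallate F9, and hydrogenolysis as in step 10 removes all thirteen benzyl groups to give 22.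

## Further compounds

F1 | step 6 | octa-O-benzyl-(−)-epigallocatechin gallate, (2R,3R) | O=C(O[C@@H]1Cc2c(OCc3ccccc3)cc(OCc3ccccc3)cc2O[C@@H]1c1cc(OCc2ccccc2)c(OCc2ccccc2)c(OCc2ccccc2)c1)c1cc(OCc2ccccc2)c(OCc2ccccc2)c(OCc2ccccc2)c1
F2 | step 6 | (2R,3R)-7-(benzyloxy)-3-hydroxy-2-[3,4,5-tris(benzyloxy)phenyl]chroman-4-one | O=C1c2ccc(OCc3ccccc3)cc2O[C@H](c2cc(OCc3ccccc3)c(OCc3ccccc3)c(OCc3ccccc3)c2)[C@H]1O
F3 | step 6 | (2R,3S)-7-(benzyloxy)-2-[3,4,5-tris(benzyloxy)phenyl]chroman-3,4-diol, C4 epimers | OC1c2ccc(OCc3ccccc3)cc2O[C@H](c2cc(OCc3ccccc3)c(OCc3ccccc3)c(OCc3ccccc3)c2)[C@H]1O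
F4 | step 4 | (2R,3R)-5,7-bis(benzyloxy)-3-(triethylsilyloxy)-2-[3,4,5-tris(benzyloxy)phenyl]chromane-8-carbaldehyde | CC[Si](CC)(CC)O[C@@H]1Cc2c(OCc3ccccc3)cc(OCc3ccccc3)c(C=O)c2O[C@@H]1c1cc(OCc2ccccc2)c(OCc2ccccc2)c(OCc2ccccc2)c1
F5 | step 4 | lithium 5-(benzyloxy)-2-lithiophenolate | [Li]Oc1cc(OCc2ccccc2)ccc1[Li]
F6 | step 9 | lower (2R,3R)-3-OSiEt3, upper (2R,3S,4S)-3-ol | CC[Si](CC)(CC)O[C@@H]1Cc2c(OCc3ccccc3)cc(OCc3ccccc3)c([C@@H]3c4ccc(OCc5ccccc5)cc4O[C@H](c4cc(OCc5ccccc5)c(OCc5ccccc5)c(OCc5ccccc5)c4)[C@H]3O)c2O[C@@H]1c1cc(OCc2ccccc2)c(OCc2ccccc2)c(OCc2ccccc2)c1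
F7 | step 9 | upper 3-O-benzyl ether of F6 | CC[Si](CC)(CC)O[C@@H]1Cc2c(OCc3ccccc3)cc(OCc3ccccc3)c([C@@H]3c4ccc(OCc5ccccc5)cc4O[C@H](c4cc(OCc5ccccc5)c(OCc5ccccc5)c(OCc5ccccc5)c4)[C@H]3OCc4ccccc4)c2O[C@@H]1c1cc(OCc2ccccc2)c(OCc2ccccc2)c(OCc2ccccc2)c1
F8 | step 9 | desilylated F7 (lower 3-OH free) | O[C@@H]1Cc2c(OCc3ccccc3)cc(OCc3ccccc3)c([C@@H]3c4ccc(OCc5ccccc5)cc4O[C@H](c4cc(OCc5ccccc5)c(OCc5ccccc5)c(OCc5ccccc5)c4)[C@H]3OCc4ccccc4)c2O[C@@H]1c1cc(OCc2ccccc2)c(OCc2ccccc2)c(OCc2ccccc2)c1
F9 | step 9 | trideca-O-benzyl target (lower 3-O-tribenzylgallate of F8) | O=C(O[C@@H]1Cc2c(OCc3ccccc3)cc(OCc3ccccc3)c([C@@H]3c4ccc(OCc5ccccc5)cc4O[C@H](c4cc(OCc5ccccc5)c(OCc5ccccc5)c(OCc5ccccc5)c4)[C@H]3OCc4ccccc4)c2O[C@@H]1c1cc(OCc2ccccc2)c(OCc2ccccc2)c(OCc2ccccc2)c1)c1cc(OCc2ccccc2)c(OCc2ccccc2)c(OCc2ccccc2)c1
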